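**Retrosynthetic overview (target numbering)**
- C9–CH3 and C9–Cl come from one-pot methyltitanium addition and chlorinative ionisation of a ring B α-bromo ketone. C8–Br and the spiro stereocentre C6 come from a hydroxyl-relayed α-bromination that desymmetrises a spiro-cyclohexadienone, followed by conjugate reduction.
- The spiro bond C5–C6 (ring A closure, key step) is made by palladium-catalysed dearomative alkenylation of a para-substituted phenol with a tethered 2-bromoalkene.
- The aryl–C1 bond is made by Friedel–Crafts union of fragment 1 (a bromonium ion from a tertiary chloride) with fragment 2, 4-(trimethylsilyl)phenol.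
- The C3–C4 bond is made by allylboration of (2R)-2-bromo-3-chloro-3-methylbutanal (from prenol by enantioselective bromochlorination) with fragment 3, a 2-bromoallyl boronate made from allene.
- Ring order: the aromatic precursor of ring B is present from the start, ring A closes in the palladium step, and ring B is then desymmetrised, saturated and functionalised.

Assumption: the SMILES is read as drawn, i.e. (2S,3R,6S,8S,9S)-2,8-dibromo-9-chloro-1,1,9-trimethyl-5-methylidenespiro[5.5]undecan-3-ol; locants in each step refer to the name of the compound under discussion.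

**Step 1**
Reactants: 1 3-methylbut-2-en-1-ol
Product: 2 (2R)-2-bromo-3-chloro-3-methylbutan-1-ol
Conditions: N-bromosuccinimide (1.05 equiv), ClTi(OiPr)3 (1.1 equiv), chiral tridentate Schiff-base ligand (20 mol %, antipode giving 2R), hexanes, −20 °C
Reagents that add atoms: N-bromosuccinimide O=C1CCC(=O)N1Br; chlorotitanium triisopropoxide CC(C)O[Ti](Cl)(OC(C)C)OC(C)C
Why: Titanium-mediated, ligand-controlled enantioselective bromochlorination of an allylic alcohol: the titanium-bound alcohol directs anti addition of Br+ (to C-2) and chloride (to the tertiary C-3, Markovnikov), and the ligand antipode fixes C-2 as R.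

**Step 2**
Reactants: 2 (2R)-2-bromo-3-chloro-3-methylbutan-1-ol
Product: 3 (2R)-2-bromo-3-chloro-3-methylbutanal
Conditions: Dess–Martin periodinane, CH2Cl2, 0 °C; used crude at once
Reagents that add atoms: none
Why: Dess–Martin oxidation of the primary alcohol runs without base, so the α-bromo stereocentre is not enolised and the β-chloride is not eliminated.

**Step 3**
Reactants: 4 propa-1,2-diene
Product: 6 2-(2-bromoprop-2-en-1-yl)-4,4,5,5-tetramethyl-1,3,2-dioxaborolane, via dibromoborane 5 (not isolated)
Conditions: BBr3, CH2Cl2, −78 °C; then pinacol, Et3N (2 equiv), −78 °C to rt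
Reagents that add atoms: boron tribromide BrB(Br)Br; pinacol CC(C)(O)C(C)(C)O
Why: Bromoboration (haloboration) of the allene places boron on the terminal and bromine on the central carbon, and esterification with pinacol gives a storable allylboronate.

**Step 4**
Reactants: 3 (2R)-2-bromo-3-chloro-3-methylbutanal; 6 2-(2-bromoprop-2-en-1-yl)-4,4,5,5-tetramethyl-1,3,2-dioxaborolane
Product: 8 (4R,5R)-2,5-dibromo-6-chloro-6-methylhept-1-en-4-ol, via boryl ether 7 (not isolated)
Conditions: CH2Cl2, −78 °C to rt; then H2O
Reagents that add atoms: none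
Why: Allylboration through a closed chair (Zimmerman–Traxler) transition state on the Cornforth conformer of the α-bromo aldehyde (C–Br anti to C=O) adds the allyl group anti to bromine, giving the 4,5-anti bromohydrin (C-4 R), while the symmetric 2-bromoallyl unit delivers the 2-bromoalkene.

**Step 5**
Reactants: 9 4-bromophenol
Product: 10 (4-bromophenoxy)(tert-butyl)dimethylsilane
Conditions: TBSCl, imidazole, DMF, rt
Reagents that add atoms: tert-butyldimethylsilyl chloride CC(C)(C)[Si](C)(C)Cl
Why: Silyl ether formation masks the phenol so that the aryl bromide can be lithiated.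

**Step 6**
Reactants: 10 (4-bromophenoxy)(tert-butyl)dimethylsilane
Product: 12 tert-butyldimethyl[4-(trimethylsilyl)phenoxy]silane, via aryllithium 11 (not isolated)
Conditions: n-BuLi, THF, −78 °C; then Me3SiCl, −78 °C to rt
Reagents that add atoms: chlorotrimethylsilane C[Si](C)(C)Cl
Why: Bromine–lithium exchange followed by electrophilic silylation installs the ipso-directing trimethylsilyl group para to oxygen.

**Step 7**
Reactants: 12 tert-butyldimethyl[4-(trimethylsilyl)phenoxy]silane
Product: 13 4-(trimethylsilyl)phenol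
Conditions: K2CO3 (0.2 equiv), MeOH, rt
Reagents that add atoms: none
Why: Base-catalysed methanolysis cleaves only the aryl silyl ether (the aryl C–Si bond is inert), freeing the phenol needed as activating group in step 8 and as nucleophile in step 9.

**Step 8**
Reactants: 8 (4R,5R)-2,5-dibromo-6-chloro-6-methylhept-1-en-4-ol; 13 4-(trimethylsilyl)phenol
Product: 14 (4R,5S)-2,5-dibromo-6-(4-hydroxyphenyl)-6-methylhept-1-en-4-ol
Conditions: 13 (3 equiv), 2,6-di-tert-butylpyridine (1.2 equiv), (CF3)2CHOH, 0 °C to rt
Reagents that add atoms: none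
Why: Friedel–Crafts alkylation by ipso-desilylation in the ionising, weakly nucleophilic solvent: the tertiary chloride ionises with anchimeric help from the vicinal bromine (bromonium ion), the silicon-activated carbon para to the hydroxyl attacks the tertiary terminus and loses the silyl group, and the C–Br stereocentre only bridges and keeps its configuration (R to S is a CIP priority change only).

**Step 9**
Reactants: 14 (4R,5S)-2,5-dibromo-6-(4-hydroxyphenyl)-6-methylhept-1-en-4-ol
Product: 15 (8S,9R)-8-bromo-9-hydroxy-7,7-dimethyl-11-methylidenespiro[5.5]undeca-1,4-dien-3-one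
Conditions: KOt-Bu (1.0 equiv), THF, 0 °C; then Pd2(dba)3 (2.5 mol %), t-BuXPhos (6 mol %), 1,4-dioxane, 80 °C
Reagents that add atoms: none
Why: Proposed new method: zerovalent palladium inserts into the C(sp2)–Br bond of the 2-bromoalkene (far faster than into the neopentyl secondary C–Br), the tethered potassium phenoxide (the only anion formed with one equivalent of base) attacks the alkenylpalladium centre through its para carbon, and C–C reductive elimination closes ring A, forming the quaternary C-6 and the exocyclic methylidene and dearomatising the phenol to the cross-conjugated dienone without creating a stereocentre (the dienone ring is symmetric) or touching C-8 and C-9; closest known reaction type: palladium-catalysed intramolecular arylative dearomatisation of para-substituted phenols by tethered aryl bromides.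

**Step 10**
Reactants: 15 (8S,9R)-8-bromo-9-hydroxy-7,7-dimethyl-11-methylidenespiro[5.5]undeca-1,4-dien-3-one
Product: 18 (6S,8S,9R)-2,8-dibromo-9-hydroxy-7,7-dimethyl-11-methylidenespiro[5.5]undeca-1,4-dien-3-one, via oxa-bridged adduct 16 (not isolated), via bromo adduct 17 (not isolated)
Conditions: Cs2CO3 (1.5 equiv), BrCCl2CCl2Br (1.05 equiv), THF, 0 °C to rt
Reagents that add atoms: 1,2-dibromo-1,1,2,2-tetrachloroethane ClC(Cl)(Br)C(Cl)(Cl)Br
Why: Proposed new method: the C-9 alkoxide can add (oxa-Michael, 2-oxabicyclo[2.2.2]octane with ring A as a boat) only to the dienone arm on its own face of ring A, the resulting enolate is the only carbon nucleophile available (the dienone has no enolisable hydrogen) and is brominated at C-2, and E1cB loss of the β-alkoxide regenerates the hydroxyl, so the hydroxyl acts as an intramolecular Morita–Baylis–Hillman-type catalyst that marks the syn arm and makes C-6 stereogenic as S; closest known reaction types: amine-catalysed α-halogenation of enones and oxa-Michael desymmetrisation of cyclohexadienones by tethered alcohols.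

**Step 11**
Reactants: 18 (6S,8S,9R)-2,8-dibromo-9-hydroxy-7,7-dimethyl-11-methylidenespiro[5.5]undeca-1,4-dien-3-one
Product: 19 (2S,6S,8S,9R)-2,8-dibromo-9-hydroxy-7,7-dimethyl-11-methylidenespiro[5.5]undecan-3-one
Conditions: [(Ph3P)CuH]6 (0.4 equiv), H2O (5 equiv), THF–benzene, 0 °C to rt
Reagents that add atoms: none
Why: Conjugate (1,4) reduction of both enone C=C bonds by the soft copper hydride leaves the isolated methylidene and the C–Br bonds alone, and axial protonation of the bromo-enolate together with the thermodynamic preference of the epimerisable α-bromo ketone (an axial bromine would be 1,3-diaxial to the axial ring A carbon C-11) places the C-2 bromine equatorial, cis to the equatorial C(CH3)2 carbon, i.e. 2S.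

**Step 12**
Reactants: 19 (2S,6S,8S,9R)-2,8-dibromo-9-hydroxy-7,7-dimethyl-11-methylidenespiro[5.5]undecan-3-one
Product: 21 (2S,3R,6S,8S,9S)-2,8-dibromo-9-chloro-1,1,9-trimethyl-5-methylidenespiro[5.5]undecan-3-ol, via titanium alkoxide 20 (not isolated)
Conditions: Me2Zn (1.1 equiv) + TiCl4 (2.2 equiv) → MeTiCl3, CH2Cl2, −78 to −30 °C; then TiCl4 (2 equiv), 2,6-di-tert-butyl-4-methylpyridine (0.2 equiv), −30 to 0 °C; aqueous work-up
Reagents that add atoms: dimethylzinc C[Zn]C; titanium tetrachloride Cl[Ti](Cl)(Cl)Cl
Why: Titanium-mediated carbonyl methylation followed by SN1 chlorination: MeTiCl3 adds to the ketone (C-3 of 19) to give a tertiary titanium alkoxide (either epimer) that ionises with TiCl4, the adjacent equatorial bromine bridges the cation so chloride enters anti to bromine, and the trans-diequatorial bromo-chloro arrangement is also the thermodynamically favoured bromonium-opening product, setting C-9 of 21 as S while the free hydroxyl is carried as its titanium alkoxide.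

**Compound list**
1 | 3-methylbut-2-en-1-ol | CC(C)=CCO | starting material
2 | (2R)-2-bromo-3-chloro-3-methylbutan-1-ol | OC[C@@H](Br)C(C)(C)Cl | intermediate
3 | (2R)-2-bromo-3-chloro-3-methylbutanal | O=C[C@@H](Br)C(C)(C)Cl | intermediate
4 | propa-1,2-diene | C=C=C | starting material
5 | dibromo(2-bromoprop-2-en-1-yl)borane | C=C(Br)CB(Br)Br | intermediate
6 | 2-(2-bromoprop-2-en-1-yl)-4,4,5,5-tetramethyl-1,3,2-dioxaborolane | C=C(Br)CB1OC(C)(C)C(C)(C)O1 | intermediate
7 | 2-{[(4R,5R)-2,5-dibromo-6-chloro-6-methylhept-1-en-4-yl]oxy}-4,4,5,5-tetramethyl-1,3,2-dioxaborolane (boryl ether of 8) | C=C(Br)C[C@@H](OB1OC(C)(C)C(C)(C)O1)[C@@H](Br)C(C)(C)Cl | intermediate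
8 | (4R,5R)-2,5-dibromo-6-chloro-6-methylhept-1-en-4-ol | C=C(Br)C[C@@H](O)[C@@H](Br)C(C)(C)Cl | intermediate
9 | 4-bromophenol | Oc1ccc(Br)cc1 | starting material
10 | (4-bromophenoxy)(tert-butyl)dimethylsilane | CC(C)(C)[Si](C)(C)Oc1ccc(Br)cc1 | intermediate
11 | {4-[(tert-butyldimethylsilyl)oxy]phenyl}lithium | [Li]c1ccc(O[Si](C)(C)C(C)(C)C)cc1 | intermediate
12 | tert-butyldimethyl[4-(trimethylsilyl)phenoxy]silane | C[Si](C)(C)c1ccc(O[Si](C)(C)C(C)(C)C)cc1 | intermediate
13 | 4-(trimethylsilyl)phenol | C[Si](C)(C)c1ccc(O)cc1 | intermediate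
14 | (4R,5S)-2,5-dibromo-6-(4-hydroxyphenyl)-6-methylhept-1-en-4-ol | C=C(Br)C[C@@H](O)[C@@H](Br)C(C)(C)c1ccc(O)cc1 | intermediate
15 | (8S,9R)-8-bromo-9-hydroxy-7,7-dimethyl-11-methylidenespiro[5.5]undeca-1,4-dien-3-one | C=C1C[C@@H](O)[C@@H](Br)C(C)(C)C12C=CC(=O)C=C2 | intermediate
16 | oxa-Michael adduct of 15: the C-9 oxygen bonded to C-1 of the syn dienone arm (2-oxabicyclo[2.2.2]octane across ring A), 4-en-3-one kept, 6S,8S,9R, both C-1 epimers | C=C1C[C@@H](O3)[C@@H](Br)C(C)(C)[C@]12C=CC(=O)CC23 | intermediate
17 | 2-bromo derivative of adduct 16 (C-2 epimers) | C=C1C[C@@H](O3)[C@@H](Br)C(C)(C)[C@]12C=CC(=O)C(Br)C23 | intermediate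
18 | (6S,8S,9R)-2,8-dibromo-9-hydroxy-7,7-dimethyl-11-methylidenespiro[5.5]undeca-1,4-dien-3-one | C=C1C[C@@H](O)[C@@H](Br)C(C)(C)[C@]12C=CC(=O)C(Br)=C2 | intermediate
19 | (2S,6S,8S,9R)-2,8-dibromo-9-hydroxy-7,7-dimethyl-11-methylidenespiro[5.5]undecan-3-one | C=C1C[C@@H](O)[C@@H](Br)C(C)(C)[C@]12CCC(=O)[C@@H](Br)C2 | intermediate
20 | bis(trichlorotitanium) alkoxide of the 3-methyl carbinol from 19 (O-3 and O-9 each bound to TiCl3, C-3 epimers) | C=C1C[C@@H](O[Ti](Cl)(Cl)Cl)[C@@H](Br)C(C)(C)[C@]12CCC(C)(O[Ti](Cl)(Cl)Cl)[C@@H](Br)C2 | intermediate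
21 | (2S,3R,6S,8S,9S)-2,8-dibromo-9-chloro-1,1,9-trimethyl-5-methylidenespiro[5.5]undecan-3-ol | C=C1C[C@@H](O)[C@@H](Br)C(C)(C)[C@]12CC[C@](C)(Cl)[C@@H](Br)C2 | target

**Step count**
Total step count: 12.
Longest linear sequence: 8 steps (1, 2, 4, 8, 9, 10, 11, 12 from compound 1; the arene branch 5, 6, 7, 8, 9, 10, 11, 12 from compound 9 is equally long), which is two thirds of the total.

**Three steps most likely to fail**

Step 8 (Friedel–Crafts union). The bromonium ion may instead be trapped by the tethered 2-bromoalkene, lose a proton, or transfer Br+ to the electron-rich arene. The fallback makes the aryl–C(CH3)2 bond by conjugate addition and sets the bromine stereocentre by enamine catalysis; it sets out from 10 and comes back at 14. Magnesium insertion into 10 gives {4-[(tert-butyldimethylsilyl)oxy]phenyl}magnesium bromide F1. F1 adds 1,4 to 3-methylbut-2-enal under CuBr·SMe2 catalysis with Me3SiCl to give the silyl enol ether tert-butyldimethyl{4-[2-methyl-4-(trimethylsilyloxy)but-3-en-2-yl]phenoxy}silane F2, which acidic work-up hydrolyses to 3-{4-[(tert-butyldimethylsilyl)oxy]phenyl}-3-methylbutanal F3. Enamine-catalysed α-bromination (the antipode of trans-2,5-diphenylpyrrolidine that gives 2S, with 4,4-dibromo-2,6-di-tert-butylcyclohexa-2,5-dienone) gives (2S)-2-bromo-3-{4-[(tert-butyldimethylsilyl)oxy]phenyl}-3-methylbutanal F4. Allylboration with 6 as in step 4 gives, through the boryl ether 2-{[(4R,5S)-2,5-dibromo-6-{4-[(tert-butyldimethylsilyl)oxy]phenyl}-6-methylhept-1-en-4-yl]oxy}-4,4,5,5-tetramethyl-1,3,2-dioxaborolane F5, the bromohydrin (4R,5S)-2,5-dibromo-6-{4-[(tert-butyldimethylsilyl)oxy]phenyl}-6-methylhept-1-en-4-ol F6. K2CO3 in MeOH then removes the aryl silyl ether to give 14.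

Step 9 (proposed new palladium-catalysed dearomative alkenylation). The alkenylpalladium intermediate may fail to engage the phenoxide para carbon, or the base may attack the bromohydrin. The fallback uses known chemistry, the gold-catalysed intramolecular ipso-Friedel–Crafts alkenylation of a phenol by a tethered terminal alkyne; it sets out from 3 and comes back at 15. Indium-mediated Barbier propargylation of 3 with propargyl bromide gives (4R,5R)-5-bromo-6-chloro-6-methylhept-1-yn-4-ol F7 under the same Cornforth control. TBSOTf and 2,6-lutidine give {[(4R,5R)-5-bromo-6-chloro-6-methylhept-1-yn-4-yl]oxy}(tert-butyl)dimethylsilane F8. Friedel–Crafts union with 13 as in step 8 gives 4-[(3S,4R)-3-bromo-4-{[tert-butyl(dimethyl)silyl]oxy}-2-methylhept-6-yn-2-yl]phenol F9. Ph3PAuNTf2 (monovalent gold, 5 mol %, CH2Cl2, rt) effects 6-exo-dig attack of the phenol para carbon on the activated alkyne and protodeauration to give (8S,9R)-8-bromo-9-{[tert-butyl(dimethyl)silyl]oxy}-7,7-dimethyl-11-methylidenespiro[5.5]undeca-1,4-dien-3-one F10. Bu4NF then removes the silyl group to give 15.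

Step 10 (proposed new hydroxyl-relayed desymmetrising bromination). The bridging oxa-Michael addition needs a boat ring A and a poorly aligned approach to the enone, so it may be too slow, and over-bromination of the marked arm is possible. The fallback uses known chemistry, the undirected nucleophile-catalysed α-bromination of cyclic enones; it sets out from 15 and comes back at 18. N-bromosuccinimide with catalytic pyridine N-oxide in MeCN brominates either arm and gives 18 together with its C-6 epimer (6R,8S,9R)-2,8-dibromo-9-hydroxy-7,7-dimethyl-11-methylidenespiro[5.5]undeca-1,4-dien-3-one F11. Chromatographic separation returns 18.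

Further compounds
F1 | step 8 | {4-[(tert-butyldimethylsilyl)oxy]phenyl}magnesium bromide | Br[Mg]c1ccc(O[Si](C)(C)C(C)(C)C)cc1
F2 | step 8 | tert-butyldimethyl{4-[2-methyl-4-(trimethylsilyloxy)but-3-en-2-yl]phenoxy}silane (E/Z mixture) | C[Si](C)(C)OC=CC(C)(C)c1ccc(O[Si](C)(C)C(C)(C)C)cc1
F3 | step 8 | 3-{4-[(tert-butyldimethylsilyl)oxy]phenyl}-3-methylbutanal | O=CCC(C)(C)c1ccc(O[Si](C)(C)C(C)(C)C)cc1
F4 | step 8 | (2S)-2-bromo-3-{4-[(tert-butyldimethylsilyl)oxy]phenyl}-3-methylbutanal | O=C[C@@H](Br)C(C)(C)c1ccc(O[Si](C)(C)C(C)(C)C)cc1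
F5 | step 8 | 2-{[(4R,5S)-2,5-dibromo-6-{4-[(tert-butyldimethylsilyl)oxy]phenyl}-6-methylhept-1-en-4-yl]oxy}-4,4,5,5-tetramethyl-1,3,2-dioxaborolane | C=C(Br)C[C@@H](OB1OC(C)(C)C(C)(C)O1)[C@@H](Br)C(C)(C)c1ccc(O[Si](C)(C)C(C)(C)C)cc1
F6 | step 8 | (4R,5S)-2,5-dibromo-6-{4-[(tert-butyldimethylsilyl)oxy]phenyl}-6-methylhept-1-en-4-ol | C=C(Br)C[C@@H](O)[C@@H](Br)C(C)(C)c1ccc(O[Si](C)(C)C(C)(C)C)cc1
F7 | step 9 | (4R,5R)-5-bromo-6-chloro-6-methylhept-1-yn-4-ol | C#CC[C@@H](O)[C@@H](Br)C(C)(C)Cl
F8 | step 9 | {[(4R,5R)-5-bromo-6-chloro-6-methylhept-1-yn-4-yl]oxy}(tert-butyl)dimethylsilane | C#CC[C@@H](O[Si](C)(C)C(C)(C)C)[C@@H](Br)C(C)(C)Cl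
F9 | step 9 | 4-[(3S,4R)-3-bromo-4-{[tert-butyl(dimethyl)silyl]oxy}-2-methylhept-6-yn-2-yl]phenol | C#CC[C@@H](O[Si](C)(C)C(C)(C)C)[C@@H](Br)C(C)(C)c1ccc(O)cc1
F10 | step 9 | (8S,9R)-8-bromo-9-{[tert-butyl(dimethyl)silyl]oxy}-7,7-dimethyl-11-methylidenespiro[5.5]undeca-1,4-dien-3-one | C=C1C[C@@H](O[Si](C)(C)C(C)(C)C)[C@@H](Br)C(C)(C)C12C=CC(=O)C=C2
F11 | step 10 | (6R,8S,9R)-2,8-dibromo-9-hydroxy-7,7-dimethyl-11-methylidenespiro[5.5]undeca-1,4-dien-3-one | C=C1C[C@@H](O)[C@@H](Br)C(C)(C)[C@@]12C=CC(=O)C(Br)=C2
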